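The central ring (C1/C2 benzoyloxy, C3/C6 aryl, C4/C5 hydroxy) is traced back to a 2,5-diaryl-3,6-dioxy-1,4-benzoquinone. Its six carbons and four oxygens show a latent twofold symmetry: aryl–C–C–O pairs C6–C1 and C3–C4 alternate with the single C–O carbons C2 and C5. One iron-mediated operation therefore joins two molecules of an aryl siloxyalkyne and two CO, making C1–C2, C2–C3, C4–C5 and C5–C6 and closing the ring at the quinone oxidation level. The precursor is the triisopropylsilyl ynol ether of 4-(benzyloxy)phenylacetylene. Afterwards the ortho-quinone tautomer is locked as a diphenylmethylene ketal, which differentiates the two oxygen pairs for benzoylation.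

Key step: step 2

Remark: the target is achiral, so no stereocentre has to be set. Dihydroxyquinone 11 is drawn as its 1,4-quinone tautomer, although step 4 goes through its 4,5-dihydroxy-1,2-benzoquinone tautomer. Commercial building blocks that leave atoms in an isolated product carry numbers; auxiliary reagents stand under Conditions only.

Step 1
Reactants: 1 1-(benzyloxy)-4-ethynylbenzene; 2 tert-butyl hydroperoxide; 3 triisopropylsilyl trifluoromethanesulfonate
Product: 6 ({[4-(benzyloxy)phenyl]ethynyl}oxy)triisopropylsilane, via lithium acetylide 4 (not isolated), via lithium ynolate 5 (not isolated)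
Conditions: n-BuLi, THF, −78 °C; LiOOtBu (from anhydrous tBuOOH and LiN(SiMe3)2, THF, −78 °C), −78 → 0 °C; iPr3SiOTf, −78 → 0 °C; non-acidic work-up
Reagents that add atoms: tert-butyl hydroperoxide, CC(C)(C)OO (used as LiOOtBu, source of the ynol oxygen); triisopropylsilyl trifluoromethanesulfonate, CC(C)[Si](OS(=O)(=O)C(F)(F)F)(C(C)C)C(C)C
Why: Julia-type oxidation of the lithium acetylide at the electrophilic peroxide oxygen should give the lithium ynolate, which the hard, bulky silyl triflate traps on oxygen (the established one-pot route from terminal alkynes to triisopropylsiloxyalkynes); the aryl benzyl ether is inert to one equivalent of n-BuLi at −78 °C.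

Step 2
Reactants: 6 ({[4-(benzyloxy)phenyl]ethynyl}oxy)triisopropylsilane (two equivalents); 7 pentacarbonyliron; 8 carbon monoxide
Product: 10 2,5-bis[4-(benzyloxy)phenyl]-3,6-bis[(triisopropylsilyl)oxy]-1,4-benzoquinone, via tricarbonyl(η4-quinone)iron complex 9 (not isolated)
Conditions: Fe(CO)5 (0.6 equiv), CO (3 atm), hν (365 nm, Pyrex), PhMe, 15 °C; then anhydrous Me3NO, acetone, 0 °C → rt
Reagents that add atoms: pentacarbonyliron, [Fe].[C-]#[O+].[C-]#[O+].[C-]#[O+].[C-]#[O+].[C-]#[O+]; carbon monoxide, [C-]#[O+]
Why: Proposed new method: photochemical loss of CO from Fe(CO)5 should let siloxyalkyne 6 bind zerovalent iron; its nucleophilic aryl-bearing carbon (C6) then adds to a carbonyl ligand (the future C5), and the oxygen-bearing carbon (C1), left on iron as a siloxycarbene-like centre, inserts a second CO (C2) to give a maleoyl-type ferracycle whose cross-conjugated, ketene-like C2 acyl is far more electrophilic than the C5 acyl (a vinylogous silyl ester), so the aryl carbon (C3) of a second alkyne adds at C2 and its oxygen-bearing carbon (C4) closes onto C5, leaving the quinone η4-bound to Fe(CO)3 (9), from which Me3NO strips the carbonyl ligands as CO2. The closest known reaction type is the light-driven formation of tricarbonyl(η4-benzoquinone)iron complexes from two dialkylalkynes and iron carbonyls, together with quinone formation from maleoyl metallacycles and alkynes; neither has been shown for siloxyalkynes. The one ring formed, the six-membered central carbocycle, closes by acylation of C4 at C5 inside the coordination sphere of iron (reductive elimination from a seven-membered ferracycle, formally a [2+2+1+1] assembly). No stereocentre is created. The step needs head-to-tail union and uptake of two CO instead of one: the electron push of the silyloxy oxygen polarises each alkyne so that every new bond joins a CO carbon to one aryl-bearing and one oxygen-bearing carbon, the two bulky iPr3SiO groups avoid each other, and CO pressure favours the second insertion over collapse to a cyclopentadienone complex.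

Step 3
Reactants: 10 2,5-bis[4-(benzyloxy)phenyl]-3,6-bis[(triisopropylsilyl)oxy]-1,4-benzoquinone
Product: 11 2,5-bis[4-(benzyloxy)phenyl]-3,6-dihydroxy-1,4-benzoquinone
Conditions: Bu4NF, THF, 0 °C; then 1 M HCl
Reagents that add atoms: none
Why: Fluoride-mediated desilylation should cleave both Si–O bonds of the vinylogous silyl esters, and acidification returns the strongly acidic dihydroxyquinone; the benzyl ethers are untouched.

Step 4
Reactants: 11 2,5-bis[4-(benzyloxy)phenyl]-3,6-dihydroxy-1,4-benzoquinone; 12 dichlorodiphenylmethane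
Product: 13 4,7-bis[4-(benzyloxy)phenyl]-2,2-diphenyl-1,3-benzodioxole-5,6-dione
Conditions: Ph2CCl2 (1.5 equiv), K2CO3, MeCN, 70 °C
Reagents that add atoms: dichlorodiphenylmethane, ClC(Cl)(c1ccccc1)c1ccccc1
Why: Diarylmethylene ketal formation with a gem-dichloride, as used for catechols: one vinylogous carboxylate oxygen is alkylated through the chlorodiphenylmethyl cation and the neighbouring ring oxygen closes the five-membered dioxole, which fixes the ortho-quinone tautomer, so only one ketal can form (on the C4/C5 oxygens) and the carbonate buffer protects the benzyl ethers from HCl.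

Step 5
Reactants: 13 4,7-bis[4-(benzyloxy)phenyl]-2,2-diphenyl-1,3-benzodioxole-5,6-dione
Product: 14 4,7-bis[4-(benzyloxy)phenyl]-2,2-diphenyl-1,3-benzodioxole-5,6-diol
Conditions: Na2S2O4, THF–H2O, rt, argon
Reagents that add atoms: none
Why: Dithionite reduction of an ortho-quinone to its catechol is standard and should leave the ketal and the benzyl ethers alone.

Step 6
Reactants: 14 4,7-bis[4-(benzyloxy)phenyl]-2,2-diphenyl-1,3-benzodioxole-5,6-diol; 15 benzoyl chloride
Product: 16 4,7-bis[4-(benzyloxy)phenyl]-2,2-diphenyl-1,3-benzodioxole-5,6-diyl dibenzoate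
Conditions: BzCl (2.5 equiv), Et3N, DMAP (cat.), CH2Cl2, 0 °C → rt, argon
Reagents that add atoms: benzoyl chloride, O=C(Cl)c1ccccc1
Why: DMAP-catalysed O-acylation of the two catechol hydroxyls; the other two ring oxygens are locked in the ketal, so the benzoates can only enter at the adjacent pair C1/C2.

Step 7
Reactants: 16 4,7-bis[4-(benzyloxy)phenyl]-2,2-diphenyl-1,3-benzodioxole-5,6-diyl dibenzoate
Product: 17 4,4'',5',6'-tetrahydroxy-[1,1':4',1''-terphenyl]-2',3'-diyl dibenzoate (4,5-dihydroxy-3,6-bis(4-hydroxyphenyl)-1,2-phenylene dibenzoate)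
Conditions: H2 (1 atm), Pd(OH)2/C, THF–EtOAc, rt
Reagents that add atoms: none
Why: Catalytic hydrogenolysis should cleave the two aryl benzyl ethers and the doubly benzylic diphenylmethylene ketal while aryl benzoates persist; no free hydroxyl lies ortho to a benzoate, so acyl migration cannot scramble the substitution pattern.

Compound list
1 | 1-(benzyloxy)-4-ethynylbenzene | C#Cc1ccc(OCc2ccccc2)cc1 | starting material
2 | tert-butyl hydroperoxide | CC(C)(C)OO | starting material
3 | triisopropylsilyl trifluoromethanesulfonate | CC(C)[Si](OS(=O)(=O)C(F)(F)F)(C(C)C)C(C)C | starting material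
4 | lithium [4-(benzyloxy)phenyl]acetylide (not isolated) | [Li]C#Cc1ccc(OCc2ccccc2)cc1 | intermediate
5 | lithium 2-[4-(benzyloxy)phenyl]ethynolate (not isolated) | [Li]OC#Cc1ccc(OCc2ccccc2)cc1 | intermediate
6 | ({[4-(benzyloxy)phenyl]ethynyl}oxy)triisopropylsilane | CC(C)[Si](OC#Cc1ccc(OCc2ccccc2)cc1)(C(C)C)C(C)C | intermediate
7 | pentacarbonyliron | [Fe].[C-]#[O+].[C-]#[O+].[C-]#[O+].[C-]#[O+].[C-]#[O+] | starting material
8 | carbon monoxide | [C-]#[O+] | starting material
9 | tricarbonyl{η4-2,5-bis[4-(benzyloxy)phenyl]-3,6-bis[(triisopropylsilyl)oxy]-1,4-benzoquinone}iron (not isolated; written as quinone plus Fe(CO)3) | O=C1C(O[Si](C(C)C)(C(C)C)C(C)C)=C(c2ccc(OCc3ccccc3)cc2)C(=O)C(O[Si](C(C)C)(C(C)C)C(C)C)=C1c1ccc(OCc2ccccc2)cc1.[Fe].[C-]#[O+].[C-]#[O+].[C-]#[O+] | intermediate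
10 | 2,5-bis[4-(benzyloxy)phenyl]-3,6-bis[(triisopropylsilyl)oxy]-1,4-benzoquinone | O=C1C(O[Si](C(C)C)(C(C)C)C(C)C)=C(c2ccc(OCc3ccccc3)cc2)C(=O)C(O[Si](C(C)C)(C(C)C)C(C)C)=C1c1ccc(OCc2ccccc2)cc1 | intermediate
11 | 2,5-bis[4-(benzyloxy)phenyl]-3,6-dihydroxy-1,4-benzoquinone | O=C1C(O)=C(c2ccc(OCc3ccccc3)cc2)C(=O)C(O)=C1c1ccc(OCc2ccccc2)cc1 | intermediate
12 | dichlorodiphenylmethane | ClC(Cl)(c1ccccc1)c1ccccc1 | starting material
13 | 4,7-bis[4-(benzyloxy)phenyl]-2,2-diphenyl-1,3-benzodioxole-5,6-dione | O=C1C(=O)C(c2ccc(OCc3ccccc3)cc2)=C2OC(c3ccccc3)(c3ccccc3)OC2=C1c1ccc(OCc2ccccc2)cc1 | intermediate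
14 | 4,7-bis[4-(benzyloxy)phenyl]-2,2-diphenyl-1,3-benzodioxole-5,6-diol | Oc1c(O)c(-c2ccc(OCc3ccccc3)cc2)c2OC(c3ccccc3)(c3ccccc3)Oc2c1-c1ccc(OCc2ccccc2)cc1 | intermediate
15 | benzoyl chloride | O=C(Cl)c1ccccc1 | starting material
16 | 4,7-bis[4-(benzyloxy)phenyl]-2,2-diphenyl-1,3-benzodioxole-5,6-diyl dibenzoate | O=C(Oc1c(OC(=O)c2ccccc2)c(-c2ccc(OCc3ccccc3)cc2)c2OC(c3ccccc3)(c3ccccc3)Oc2c1-c1ccc(OCc2ccccc2)cc1)c1ccccc1 | intermediate
17 | 4,4'',5',6'-tetrahydroxy-[1,1':4',1''-terphenyl]-2',3'-diyl dibenzoate | O=C(Oc1c(OC(=O)c2ccccc2)c(-c2ccc(O)cc2)c(O)c(O)c1-c1ccc(O)cc1)c1ccccc1 | target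
18 | 2,3,5,6-tetrabromo-1,4-benzoquinone (used only in the fallback to step 2) | O=C1C(Br)=C(Br)C(=O)C(Br)=C1Br | starting material
19 | [4-(benzyloxy)phenyl]boronic acid (used only in the fallback to step 2) | OB(O)c1ccc(OCc2ccccc2)cc1 | starting material
20 | ethyl 4-(benzyloxy)benzoate (used only in the fallback to step 1) | CCOC(=O)c1ccc(OCc2ccccc2)cc1 | starting material

Total step count: 7
Longest linear sequence: 7 steps (from compound 1 to compound 17)

Steps most likely to fail

Step 2 (Proposed new method). The two alkynes may couple on iron with uptake of only one CO and closure to a five-membered ring, or head to head. The ynol ether may also be lost through silyl migration or dimerisation before it is carbonylated, and the silyl groups may be lost during oxidative decomplexation. The fallback uses known chemistry and abandons the alkyne building block. It therefore sets out from the commercial compounds 18 and 19, not from a route intermediate, and comes back to the route at compound 11. Methanolysis of 18 (NaOMe, MeOH, 0 °C → rt; addition–elimination at two para-related C–Br positions) should give 2,5-dibromo-3,6-dimethoxy-1,4-benzoquinone F1. Double Suzuki–Miyaura coupling with 19 (Pd(PPh3)4, CsF, 1,4-dioxane, 90 °C) should give 2,5-bis[4-(benzyloxy)phenyl]-3,6-dimethoxy-1,4-benzoquinone F2. Hydrolysis of the two vinylogous methyl esters (NaOH, aqueous dioxane, 60 °C; then HCl) should give 11, and steps 4 to 7 follow unchanged.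

Step 4. Ring closure may stall after the first O-alkylation of the ambident dihydroxyquinone, with hydrolysis back to starting material on work-up, or acid set free may cause loss of benzyl ethers. The fallback inverts reduction and ketal formation. It sets out from compound 11 and comes back at compound 14, bypassing 13. Dithionite reduction (Na2S2O4, THF–H2O, argon) should give 3,6-bis[4-(benzyloxy)phenyl]benzene-1,2,4,5-tetrol F3, an ordinary bis-catechol. One catechol pair is then ketalised with a deficiency of Ph2CCl2 (0.9 equiv, K2CO3, degassed MeCN, 60 °C; standard catechol protection). Mono-ketal 14 is separated from bis-ketal and from unreacted F3, which returns to 11 on air oxidation and is recycled, and the route resumes at step 6. The desymmetrisation is then statistical and no longer inherent.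

Step 1. Oxygen transfer to the acetylide may be incomplete, and the ynol ether may suffer hydrolysis or O-to-C silyl migration during isolation. The fallback generates the same ynolate by a carbenoid rearrangement (Kowalski ester homologation) and not by oxidation. It sets out from commercial compound 20 and comes back at compound 5, and hence at 6. Ester 20 is treated with LiCHBr2 (from CH2Br2 and lithium 2,2,6,6-tetramethylpiperidide, THF, −78 °C), then LiN(SiMe3)2, to give lithium 1-[4-(benzyloxy)phenyl]-2,2-dibromoethen-1-olate F4, which is not isolated. n-BuLi (−78 °C → rt) effects bromine–lithium exchange, and aryl migration in the resulting carbenoid should give ynolate 5, which iPr3SiOTf silylates on oxygen as in step 1.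

Further compounds
F1 | step 2 | 2,5-dibromo-3,6-dimethoxy-1,4-benzoquinone | COC1=C(Br)C(=O)C(OC)=C(Br)C1=O
F2 | step 2 | 2,5-bis[4-(benzyloxy)phenyl]-3,6-dimethoxy-1,4-benzoquinone | COC1=C(c2ccc(OCc3ccccc3)cc2)C(=O)C(OC)=C(c2ccc(OCc3ccccc3)cc2)C1=O
F3 | step 4 | 3,6-bis[4-(benzyloxy)phenyl]benzene-1,2,4,5-tetrol | Oc1c(O)c(-c2ccc(OCc3ccccc3)cc2)c(O)c(O)c1-c1ccc(OCc2ccccc2)cc1
F4 | step 1 | lithium 1-[4-(benzyloxy)phenyl]-2,2-dibromoethen-1-olate | [Li]OC(=C(Br)Br)c1ccc(OCc2ccccc2)cc1
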